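**Plan**

- Target numbering: oxolane O1, C2 (aryl), C3 (CH2OH), C4 (3,4,5-trimethoxybenzyl), C5 (ring CH2); 2,3-trans, 3,4-cis, (2S,3R,4R).
- Retrosynthesis: the aryl–carbon bond and the benzylic oxygen of the C4 side chain are cut first, leaving a γ-lactone (ring A) that joins the C4 carbonyl carbon to the C3 CH2O arm. Then C4–C5 is cut, and last C2–C3 (aldol).
- Enabling feature: C5 is the one ring carbon without a substituent, a CH2 between O1 and C4. It can therefore start as the CH3 of a methyl ether on the C2 oxygen and be bonded to C4 once C4 is a carbenoid carbon next to the ring A carbonyl.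
- Forward order: aldol (C2–C3), monocyclic butyrolactone (ring A), diazo transfer, C–H insertion closing the oxolane (ring B) onto ring A, opening of ring A by an aryllithium, benzylic deoxygenation.
- Stereochemistry: C2 and C3 come from the auxiliary-controlled syn-aldol with (S)-4-benzyl-2-oxazolidinone; C4 comes from the compulsory cis fusion of the two five-membered rings in the insertion.

Key step: step 8

Remark: lithium salts of numbered compounds and the O-metal forms of products that are released on work-up are counted with their parent compounds; the catalyst-bound carbenoid of step 8 is a catalytic intermediate and carries no number.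

**Route**

Step 1
Reactants: 1 (S)-4-benzyl-2-oxazolidinone; 2 pent-4-enoyl chloride
Product: 3 (S)-4-benzyl-3-(pent-4-enoyl)oxazolidin-2-one
Conditions: n-BuLi, THF, −78 °C; then 2, −78 → 0 °C
Reagents that add atoms: none
Why: N-acylation of the lithiated oxazolidinone by an acid chloride is the standard entry to Evans imides and neither forms nor touches a stereocentre.

Step 2
Reactants: 3 (S)-4-benzyl-3-(pent-4-enoyl)oxazolidin-2-one; 4 3,4,5-trimethoxybenzaldehyde
Product: 6 (4S)-4-benzyl-3-[(2S)-2-[(S)-hydroxy(3,4,5-trimethoxyphenyl)methyl]pent-4-enoyl]oxazolidin-2-one, via Z-dibutylboron enolate 5 (not isolated)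
Conditions: Bu2BOTf, iPr2NEt, CH2Cl2, 0 °C; 4, −78 → 0 °C; pH 7 buffer, MeOH, 30% H2O2
Reagents that add atoms: dibutylboron triflate, CCCCB(CCCC)OS(=O)(=O)C(F)(F)F (its Bu2B group is carried only by intermediate 5 and is lost on work-up)
Why: Evans syn-aldol reaction, in which the Z-boron enolate meets the aldehyde in a closed Zimmerman–Traxler chair on the face away from the auxiliary benzyl group, so the imide α-carbon (target C3) and the carbinol carbon (target C2) are both set in the syn relationship that becomes 2,3-trans in the oxolane.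

Step 3
Reactants: 6 the syn-aldol adduct
Product: 7 (4S)-4-benzyl-3-[(2S)-2-[(S)-methoxy(3,4,5-trimethoxyphenyl)methyl]pent-4-enoyl]oxazolidin-2-one
Conditions: Me3OBF4, 1,8-bis(dimethylamino)naphthalene, 4 Å MS, CH2Cl2, 0 °C → rt
Reagents that add atoms: trimethyloxonium tetrafluoroborate, C[O+](C)C.F[B-](F)(F)F
Why: O-methylation with Meerwein's salt and a non-nucleophilic proton scavenger alkylates the hydroxyl without forming an alkoxide, so retro-aldol cleavage and acyl migration are avoided and both stereocentres are kept; this methyl carbon is the future C5.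

Step 4
Reactants: 7 the O-methylated imide
Product: 8 (2R)-2-[(S)-methoxy(3,4,5-trimethoxyphenyl)methyl]pent-4-en-1-ol
Conditions: LiBH4, MeOH (1.1 equiv), THF, 0 °C
Reagents that add atoms: none
Why: Reductive cleavage of the N-acyl oxazolidinone with LiBH4 gives the primary alcohol (the future C3 hydroxymethyl) and returns auxiliary 1, without epimerising the α-centre.

Step 5
Reactants: 8 the pentenol
Product: 11 (4R)-4-[(S)-methoxy(3,4,5-trimethoxyphenyl)methyl]oxolan-2-ol (anomer mixture), via triol 9 (not isolated), via hydroxy aldehyde 10 (not isolated)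
Conditions: OsO4 (2 mol%), NaIO4, 2,6-lutidine, 1,4-dioxane/H2O, rt
Reagents that add atoms: OsO4, O=[Os](=O)(=O)=O (delivers the oxygen that ends as the lactol hydroxyl; turned over by NaIO4, [Na+].[O-]I(=O)(=O)=O)
Why: Lemieux–Johnson oxidation (catalytic dihydroxylation, then periodate glycol cleavage) removes the terminal carbon without ozone, which could attack the electron-rich arene, and the aldehyde is trapped at once by the primary hydroxyl as a five-membered lactol.

Step 6
Reactants: 11 the lactol
Product: 12 (4R)-4-[(S)-methoxy(3,4,5-trimethoxyphenyl)methyl]oxolan-2-one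
Conditions: TEMPO (10 mol%), PhI(OAc)2, CH2Cl2, rt
Reagents that add atoms: none
Why: Oxoammonium (TEMPO) oxidation of a lactol to the lactone with PhI(OAc)2 as terminal oxidant is mild, leaves the benzylic ether and the arene alone and cannot epimerise the β-centre.

Step 7
Reactants: 12 the butyrolactone
Product: 14 (4R)-3-diazo-4-[(S)-methoxy(3,4,5-trimethoxyphenyl)methyl]oxolan-2-one, via trifluoroacetyl lactone 13 (not isolated)
Conditions: LiN(SiMe3)2, THF, −78 °C; CF3CO2CH2CF3, −78 °C; aq. HCl work-up; then MsN3, Et3N, H2O (1 equiv), MeCN, rt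
Reagents that add atoms: methanesulfonyl azide, CS(=O)(=O)N=[N+]=[N-] (the two diazo nitrogens); 2,2,2-trifluoroethyl trifluoroacetate, O=C(OCC(F)(F)F)C(F)(F)F (its CF3CO group is carried only by intermediate 13)
Why: Regitz-type deacylative (detrifluoroacetylative) diazo transfer, in which the lactone enolate is first C-acylated at its only α-position and the sulfonyl azide then transfers N2 with loss of the trifluoroacetyl group; neither stereocentre is acidic and no β-leaving group is available to the enolate.

Step 8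
Reactants: 14 the α-diazo lactone
Product: 15 (1R,5R,6S)-6-(3,4,5-trimethoxyphenyl)-3,7-dioxabicyclo[3.3.0]octan-2-one (cis-fused; aryl on the convex face)
Conditions: Rh2(NHCOCH3)4 (2 mol%), CH2Cl2, 40 °C, slow addition of 14
Reagents that add atoms: none
Why: Rh2(NHCOCH3)4 (divalent rhodium) expels N2 from 14 to give an electrophilic carbenoid at the lactone α-carbon (future C4), which inserts into a C–H bond of the methoxy group through a three-centre, hydride-transfer-like transition state and so forms C4–C5. The closest known reaction type is the dirhodium-catalysed 1,5 C–H insertion next to an ether oxygen from α-diazo γ-butyrolactones, used for furofuranone lignan cores; insertion into an O–CH3 group is the less usual variant of it. The oxolane (ring B) closes in the 1,5 mode, its five members being the carbenoid carbon, C3, C2, O1 and the former methyl carbon. The only new stereocentre, C4, is fixed by the ring fusion, since two fused five-membered rings can only be cis-fused; C2 and C3 are untouched, so the aryl group ends on the convex face. The step needs chemoselectivity for the methoxy C–H over 1,2-hydride shift from C3–H (butenolide), attack on the aryl ortho carbon (also 1,5) and oxonium ylide formation. The ether oxygen makes the three equivalent O–CH3 hydrogens the most hydridic C–H within reach, the ylide would need a four-membered ring, and the electron-rich acetamidate ligands temper the carbenoid so that insertion into the activated C–H should be preferred to aromatic substitution, while slow addition limits carbene dimerisation.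

Step 9
Reactants: 15 the bicyclic lactone; 16 5-bromo-1,2,3-trimethoxybenzene
Product: 18 (3,4,5-trimethoxyphenyl)[(3R,4R,5S)-4-(hydroxymethyl)-5-(3,4,5-trimethoxyphenyl)oxolan-3-yl]methanol (carbinol epimers), via keto alcohol 17 (not isolated)
Conditions: 16, n-BuLi, THF, −78 °C; then 15, −78 °C; MeOH, NaBH4, −78 → 0 °C; H2O work-up
Reagents that add atoms: none
Why: Addition of an aryllithium (from bromine–lithium exchange) to the lactone should stop after one addition because the tetrahedral lithium hemiketal persists at −78 °C, and borohydride reduction of the released aryl ketone gives the diol; the carbinol configuration is irrelevant because that oxygen is removed later.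

Step 10
Reactants: 18 the diol
Product: 19 [(3R,4R,5S)-4-(acetoxymethyl)-5-(3,4,5-trimethoxyphenyl)oxolan-3-yl](3,4,5-trimethoxyphenyl)methyl acetate
Conditions: Ac2O, pyridine, DMAP (10 mol%), CH2Cl2, 0 °C → rt
Reagents that add atoms: acetic anhydride, CC(=O)OC(C)=O
Why: DMAP-catalysed acetylation under basic conditions turns the benzylic hydroxyl into a group that palladium cleaves readily and avoids the acid that would cyclodehydrate the 1,4-diol to a furofuran.

Step 11
Reactants: 19 the diacetate
Product: 20 [(2S,3R,4R)-4-(3,4,5-trimethoxybenzyl)-2-(3,4,5-trimethoxyphenyl)oxolan-3-yl]methyl acetate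
Conditions: H2 (1 atm), Pd/C (10 wt% Pd), Et3N (1.2 equiv), EtOAc, rt
Reagents that add atoms: none
Why: Hydrogenolysis of a benzylic ester C–O bond, in which acetate is a much better leaving group on palladium than the alkoxide of the ring ether, while the amine buffers the acetic acid released and retards benzyl ether cleavage, so only the exocyclic benzylic C–O should be cut; the primary acetate is inert and no ring stereocentre is involved.

Step 12
Reactants: 20 the monoacetate
Product: 21 [(2S,3R,4R)-4-(3,4,5-trimethoxybenzyl)-2-(3,4,5-trimethoxyphenyl)oxolan-3-yl]methanol (target)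
Conditions: K2CO3 (0.2 equiv), MeOH, rt
Reagents that add atoms: none
Why: Zemplén-type transesterification of the primary acetate with methanol under mild carbonate catalysis frees the C3 hydroxymethyl group without affecting the ethers or any stereocentre.

**Compound list**

1 | (S)-4-benzyl-2-oxazolidinone | O=C1N[C@@H](Cc2ccccc2)CO1 | starting material
2 | pent-4-enoyl chloride | C=CCCC(=O)Cl | starting material
3 | (S)-4-benzyl-3-(pent-4-enoyl)oxazolidin-2-one | C=CCCC(=O)N1[C@@H](Cc2ccccc2)COC1=O | intermediate
4 | 3,4,5-trimethoxybenzaldehyde | COc1cc(C=O)cc(OC)c1OC | starting material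
5 | Z-dibutylboron enolate of 3 | C=CC/C=C(\OB(CCCC)CCCC)N1[C@@H](Cc2ccccc2)COC1=O | intermediate (not isolated)
6 | (4S)-4-benzyl-3-[(2S)-2-[(S)-hydroxy(3,4,5-trimethoxyphenyl)methyl]pent-4-enoyl]oxazolidin-2-one | C=CC[C@H](C(=O)N1[C@@H](Cc2ccccc2)COC1=O)[C@H](O)c1cc(OC)c(OC)c(OC)c1 | intermediate
7 | (4S)-4-benzyl-3-[(2S)-2-[(S)-methoxy(3,4,5-trimethoxyphenyl)methyl]pent-4-enoyl]oxazolidin-2-one | C=CC[C@H](C(=O)N1[C@@H](Cc2ccccc2)COC1=O)[C@H](OC)c1cc(OC)c(OC)c(OC)c1 | intermediate
8 | (2R)-2-[(S)-methoxy(3,4,5-trimethoxyphenyl)methyl]pent-4-en-1-ol | C=CC[C@H](CO)[C@H](OC)c1cc(OC)c(OC)c(OC)c1 | intermediate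
9 | (4R,5S)-4-(hydroxymethyl)-5-methoxy-5-(3,4,5-trimethoxyphenyl)pentane-1,2-diol (C2 epimers) | OCC(O)C[C@H](CO)[C@H](OC)c1cc(OC)c(OC)c(OC)c1 | intermediate (not isolated)
10 | (3R,4S)-3-(hydroxymethyl)-4-methoxy-4-(3,4,5-trimethoxyphenyl)butanal | O=CC[C@H](CO)[C@H](OC)c1cc(OC)c(OC)c(OC)c1 | intermediate (not isolated)
11 | (4R)-4-[(S)-methoxy(3,4,5-trimethoxyphenyl)methyl]oxolan-2-ol (anomer mixture) | OC1OC[C@H]([C@H](OC)c2cc(OC)c(OC)c(OC)c2)C1 | intermediate
12 | (4R)-4-[(S)-methoxy(3,4,5-trimethoxyphenyl)methyl]oxolan-2-one | O=C1OC[C@H]([C@H](OC)c2cc(OC)c(OC)c(OC)c2)C1 | intermediate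
13 | (4R)-4-[(S)-methoxy(3,4,5-trimethoxyphenyl)methyl]-3-(trifluoroacetyl)oxolan-2-one (C3 undefined) | O=C1OC[C@H]([C@H](OC)c2cc(OC)c(OC)c(OC)c2)C1C(=O)C(F)(F)F | intermediate (not isolated)
14 | (4R)-3-diazo-4-[(S)-methoxy(3,4,5-trimethoxyphenyl)methyl]oxolan-2-one | O=C1OC[C@H]([C@H](OC)c2cc(OC)c(OC)c(OC)c2)C1=[N+]=[N-] | intermediate (key-step precursor)
15 | (1R,5R,6S)-6-(3,4,5-trimethoxyphenyl)-3,7-dioxabicyclo[3.3.0]octan-2-one | O=C1OC[C@@H]2[C@@H](c3cc(OC)c(OC)c(OC)c3)OC[C@H]12 | intermediate (key-step product)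
16 | 5-bromo-1,2,3-trimethoxybenzene | COc1cc(Br)cc(OC)c1OC | starting material
17 | [(3R,4R,5S)-4-(hydroxymethyl)-5-(3,4,5-trimethoxyphenyl)oxolan-3-yl](3,4,5-trimethoxyphenyl)methanone | O=C(c1cc(OC)c(OC)c(OC)c1)[C@H]1CO[C@H](c2cc(OC)c(OC)c(OC)c2)[C@H]1CO | intermediate (not isolated)
18 | (3,4,5-trimethoxyphenyl)[(3R,4R,5S)-4-(hydroxymethyl)-5-(3,4,5-trimethoxyphenyl)oxolan-3-yl]methanol (carbinol epimers) | OC(c1cc(OC)c(OC)c(OC)c1)[C@H]1CO[C@H](c2cc(OC)c(OC)c(OC)c2)[C@H]1CO | intermediate
19 | [(3R,4R,5S)-4-(acetoxymethyl)-5-(3,4,5-trimethoxyphenyl)oxolan-3-yl](3,4,5-trimethoxyphenyl)methyl acetate (carbinol epimers) | CC(=O)OC(c1cc(OC)c(OC)c(OC)c1)[C@H]1CO[C@H](c2cc(OC)c(OC)c(OC)c2)[C@H]1COC(C)=O | intermediate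
20 | [(2S,3R,4R)-4-(3,4,5-trimethoxybenzyl)-2-(3,4,5-trimethoxyphenyl)oxolan-3-yl]methyl acetate | COc1cc(C[C@H]2CO[C@H](c3cc(OC)c(OC)c(OC)c3)[C@H]2COC(C)=O)cc(OC)c1OC | intermediate
21 | [(2S,3R,4R)-4-(3,4,5-trimethoxybenzyl)-2-(3,4,5-trimethoxyphenyl)oxolan-3-yl]methanol | COc1cc(C[C@H]2CO[C@H](c3cc(OC)c(OC)c(OC)c3)[C@H]2CO)cc(OC)c1OC | target

**Count and risks**

Total step count: 12. Longest linear sequence: 12 steps (1 and 2 to 21); aryl bromide 16 enters directly in step 9.

Steps most likely to fail:

1. Step 8. The carbenoid may be consumed by 1,2-hydride migration from the neighbouring ring C–H, or by attack on the aryl ortho carbon, faster than it inserts into the unactivated-but-for-oxygen methyl C–H. Fallback (same C4–C5 bond, made by ionic means): setting out from aldol adduct 6, the hydroxyl would be capped with MOMCl and iPr2NEt to give the methoxymethyl ether imide F1. LiBH4 cleavage as in step 4 would give the alcohol F2, Lemieux–Johnson cleavage as in step 5 the lactol F3, and TEMPO/PhI(OAc)2 oxidation as in step 6 the lactone F4. LiN(SiMe3)2 and Me3SiCl would convert F4 into the silyl ketene acetal F5. TiCl4 in CH2Cl2 at −78 °C would then ionise the MOM group to an oxocarbenium ion that the ketene acetal captures intramolecularly (a directed Mukaiyama-type alkylation by an alkoxymethyl ether), closing ring B and returning to the route at 15.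

2. Step 11. The ring C2–O1 bond is also benzylic to an electron-rich arene and may be cleaved at a rate comparable to the acetate, opening the oxolane. Fallback (radical deoxygenation, which leaves benzylic ethers alone): setting out from diol 18, TBSCl and imidazole would silylate the primary hydroxyl to give the silyl ether F6. NaH, CS2 and MeI would give the benzylic xanthate F7, and Barton–McCombie reduction (Bu3SnH, AIBN, toluene, 80 °C) the silyl ether F8 of the target. Bu4NF would then return to the route at 21.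

3. Step 9. A second aryllithium may add to ketone set free by premature collapse of the hemiketal, or C4 may epimerise through the open keto form under the basic quench. Fallback (aldehyde oxidation level instead of ketone): setting out from lactone 15, i-Bu2AlH in toluene at −78 °C would give the bicyclic lactol F9. The Grignard reagent 3,4,5-(MeO)3C6H2MgBr (from 16 and Mg, THF) would then add to its open hydroxy-aldehyde form and return to the route at diol 18.

**Further compounds**

F1 | step 8 | (4S)-4-benzyl-3-[(2S)-2-[(S)-(methoxymethoxy)(3,4,5-trimethoxyphenyl)methyl]pent-4-enoyl]oxazolidin-2-one | C=CC[C@H](C(=O)N1[C@@H](Cc2ccccc2)COC1=O)[C@H](OCOC)c1cc(OC)c(OC)c(OC)c1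
F2 | step 8 | (2R)-2-[(S)-(methoxymethoxy)(3,4,5-trimethoxyphenyl)methyl]pent-4-en-1-ol | C=CC[C@H](CO)[C@H](OCOC)c1cc(OC)c(OC)c(OC)c1
F3 | step 8 | (4R)-4-[(S)-(methoxymethoxy)(3,4,5-trimethoxyphenyl)methyl]oxolan-2-ol (anomer mixture) | OC1OC[C@H]([C@H](OCOC)c2cc(OC)c(OC)c(OC)c2)C1
F4 | step 8 | (4R)-4-[(S)-(methoxymethoxy)(3,4,5-trimethoxyphenyl)methyl]oxolan-2-one | O=C1OC[C@H]([C@H](OCOC)c2cc(OC)c(OC)c(OC)c2)C1
F5 | step 8 | {[(4R)-4-[(S)-(methoxymethoxy)(3,4,5-trimethoxyphenyl)methyl]-4,5-dihydrofuran-2-yl]oxy}trimethylsilane | C[Si](C)(C)OC1=C[C@@H]([C@H](OCOC)c2cc(OC)c(OC)c(OC)c2)CO1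
F6 | step 11 | [(3R,4R,5S)-4-{[(tert-butyldimethylsilyl)oxy]methyl}-5-(3,4,5-trimethoxyphenyl)oxolan-3-yl](3,4,5-trimethoxyphenyl)methanol | OC(c1cc(OC)c(OC)c(OC)c1)[C@H]1CO[C@H](c2cc(OC)c(OC)c(OC)c2)[C@H]1CO[Si](C)(C)C(C)(C)C
F7 | step 11 | O-{[(3R,4R,5S)-4-{[(tert-butyldimethylsilyl)oxy]methyl}-5-(3,4,5-trimethoxyphenyl)oxolan-3-yl](3,4,5-trimethoxyphenyl)methyl} S-methyl dithiocarbonate | CSC(=S)OC(c1cc(OC)c(OC)c(OC)c1)[C@H]1CO[C@H](c2cc(OC)c(OC)c(OC)c2)[C@H]1CO[Si](C)(C)C(C)(C)C
F8 | step 11 | tert-butyldimethyl{[(2S,3R,4R)-4-(3,4,5-trimethoxybenzyl)-2-(3,4,5-trimethoxyphenyl)oxolan-3-yl]methoxy}silane | COc1cc(C[C@H]2CO[C@H](c3cc(OC)c(OC)c(OC)c3)[C@H]2CO[Si](C)(C)C(C)(C)C)cc(OC)c1OC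
F9 | step 9 | (1R,5R,6S)-6-(3,4,5-trimethoxyphenyl)-3,7-dioxabicyclo[3.3.0]octan-2-ol (anomer mixture) | OC1OC[C@@H]2[C@@H](c3cc(OC)c(OC)c(OC)c3)OC[C@H]12
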